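The earlier runs and the new flask are calculated for an exercise, noise included.

Decide first which species to follow in the Tuesday flask: follow E, not Z. E is the limiting reagent there, with Z charged at 5.33 times its amount.

| setting | Monday's | Thursday's | Friday's | Tuesday's |
|---|---|---|---|---|
| Z | 0.400 M | 0.240 M | 0.400 M | 0.800 M |
| E | 0.440 M | 0.280 M | 0.880 M | 0.150 M |
| J | 8.00 × 10⁻⁴ M | 8.00 × 10⁻⁴ M | 8.00 × 10⁻⁴ M | 8.00 × 10⁻⁴ M |
| time |  |  |  | 160 min |

| Monday's run: time / min | Monday's run: [Z] / M | Thursday's run: time / min | Thursday's run: [Z] / M | Friday's run: time / min | Friday's run: [Z] / M |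
|---|---|---|---|---|---|
| 6.4 | 0.3915 | 6.4 | 0.2354 | 6.4 | 0.3828 |
| 14 | 0.3786 | 14 | 0.2291 | 14 | 0.3629 |
| 32 | 0.3569 | 32 | 0.2184 | 32 | 0.3203 |
| 72 | 0.3151 | 72 | 0.1982 | 72 | 0.2479 |
| 160 | 0.2384 | 160 | 0.1571 | 160 | 0.1396 |

(readings scatter by 0.001 M)

- order of the initial rate in [E], near the charge of the Monday's run, the rate being that where two percent of its Z are G
- order of the initial rate in [Z], near the charge of the Monday's run, the rate being that where two percent of its Z are G (one fixed amount of G, the same in the runs compared)
- the Thursday's run starts with 0.160 M less of Z and of E than the Monday's run, and with no G. Compared where both hold the same amount of Z, once fifteen percent of what the Thursday's run was charged with has turned into G, is the Thursday's run faster, slower or alike (within a tenth)?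
- Z in the Tuesday's run at 160 min, as a share of the Z charged
- which of these the readings show (the substrate kills the catalyst / an uncatalysed path runs beside / the product binds the second partner)

- Overall: Z + E -> G, with J as catalyst.
- Constant volume, constant temperature.
- The analysis sees a species whether free or bound.
- "The second partner" is E.
- An order is taken over about fifteen percent of the charge, up and down.

Turn the question round. In the Tuesday flask, the lowest share of Z that the charge allows is

share floor = 1 − (E charged / Z charged) = 81.2 %

To get close to that floor, E must be used up within 160 min. Call κ the share of the E present that turns into G per minute. Over the first 32 min, Monday's run reads 0.00322 min⁻¹ at a mean Z of 0.378 M. Thursday's run reads 0.00251 min⁻¹ at a mean Z of 0.229 M. My own choice is a straight line through these two readings, κ = a + b[Z]: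

b = 0.00477 L mol⁻¹ min⁻¹
a = 0.00142 min⁻¹

Thursday's point rests on 0.0216 M of Z lost, so the scatter of 0.001 M makes it uncertain by 4.63 %.

The small thing in the Tuesday flask is the fall of Z. So hold Z at its charge, which makes that run pseudo-first-order in E, and reckon the fall of Z from what E loses. The quantity to carry is κ at Tuesday's Z, the share of E used per minute:

κ = a + b × Z charged = 0.00523 min⁻¹
n = κ × time = 0.836 lifetimes of E
Z lost = E charged × (1 − exp(−n)) = 0.0850 M
Z left = 89.4 % of the charge

For the opposite outcome, take 3 lifetimes, which leave 4.98 % of E. That needs κ = 0.0187 min⁻¹, which is 3.58 times what the line gives. So I expect the Tuesday flask to stand above the floor at 160 min, with E still present.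

The forecast gave 87 % of the Z charge left in the Tuesday flask at 160 min (range 82 % to 92 %), orders of 0.8 in E and 0.65 in Z near Monday's charge, alike for Thursday against Monday, and "an uncatalysed path runs beside". Its ground for Tuesday: “On Tuesday, E is limiting, so Z cannot fall below 81%.” My figure stands higher than its central value.

The Tuesday flask holds 89.1 % of its Z charge at 160 min; Thursday against Monday comes out alike, and the answer to the last question is "an uncatalysed path runs beside". Near Monday's charge the order in Z is 0.72, and the order in E is 0.95, higher than the forecast's 0.8.

    J + Z → JZ (8.880 L mol⁻¹ min⁻¹)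
    JZ + E → G + J (1.866 L mol⁻¹ min⁻¹)
    Z + E → G (0.005298 L mol⁻¹ min⁻¹)

Tuesday's E went through 0.867 lifetimes against my 0.836. Taking κ down the line to the mean Z and E of the Friday run, while G grows to a quarter of its Z charge, gives 39.1 min for that stretch, and the Friday run took 42.7 min. Early in the Tuesday flask, once J had met Z and with Z and E still near their charges, nearly all of J sat as JZ, and JZ + E → G + J used E at a share of 0.00144 min⁻¹, while Z + E → G used more, 0.00424 min⁻¹. Both steps ran on together, and at 160 min the Tuesday flask still held 0.0630 M of E.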